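Ring atoms are lettered a (C–OAc), b (CH2), c (CHMe), d and f (cyclopropane CH), g and h (butenolide α and β carbons) and i (CH bearing the side chain). The eight-membered ring is cut at f–g. The feature used: the oxygen on a and carbon f end a five-carbon run (a–b–c–d–f), and g becomes the doubly activated methylene of a β-keto ester once h is a ketone. An acyclic, stereodefined hydroxy acetal β-keto ester is ionised to an a–O–f oxocarbenium ion that g captures. One operation closes a tetrahydropyran and a pyranone ring whose common periphery is the cyclooctane. Bridge opening, butenolide annulation, inversion at a, cyclopropanation of d=f and a Schenck ene reaction follow.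

Key step: step 10

Remark: j denotes the side-chain methine carbon attached to i.
Assumption: the quinidine-series catalyst is taken to open 1 to the (S)-half-ester 2. Should the sense be opposite, the pseudoenantiomeric (DHQ)2AQN is used and nothing else changes.

Step 1
Reactants: 1 3-methylglutaric anhydride
Product: 2 (S)-5-methoxy-3-methyl-5-oxopentanoic acid
Conditions: MeOH (10 equiv), hydroquinidine (anthraquinone-1,4-diyl) diether [(DHQD)2AQN, cat.], Et2O, −40 °C
Reagents that add atoms: methanol, CO
Why: Alkaloid-catalysed enantioselective methanolysis (desymmetrisation of a prochiral cyclic anhydride) tells the two enantiotopic carbonyl groups apart and so fixes centre c, and any minor enantiomer becomes a separable diastereomer after step 7.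

Step 2
Reactants: 2 (S)-5-methoxy-3-methyl-5-oxopentanoic acid
Product: 3 methyl (S)-5-hydroxy-3-methylpentanoate
Conditions: BH3·SMe2, THF, 0 °C → rt; H2O
Reagents that add atoms: none
Why: Borane reduces a free carboxylic acid through its acyloxyborane far faster than a methyl ester (chemoselective acid reduction), and c is not touched.

Step 3
Reactants: 3 methyl (S)-5-hydroxy-3-methylpentanoate
Product: 4 methyl (S)-3-methyl-5-oxopentanoate
Conditions: 2,2,6,6-tetramethylpiperidine-1-oxyl (TEMPO, cat.), PhI(OAc)2, CH2Cl2, rt
Reagents that add atoms: none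
Why: Oxoammonium (TEMPO) oxidation stops at the aldehyde under nearly neutral conditions, which also avoids lactonisation of the δ-hydroxy ester.

Step 4
Reactants: 4 methyl (S)-3-methyl-5-oxopentanoate
Product: 5 methyl (S)-5,5-dimethoxy-3-methylpentanoate
Conditions: HC(OMe)3, TsOH·H2O (cat.), MeOH, rt
Reagents that add atoms: trimethyl orthoformate, COC(OC)OC
Why: Acid-catalysed acetalisation driven by the orthoformate masks the future carbon f while the ester stays inert.

Step 5
Reactants: 5 methyl (S)-5,5-dimethoxy-3-methylpentanoate
Product: 6 (R)-5,5-dimethoxy-3-methylpentanal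
Conditions: i-Bu2AlH (1.05 equiv), CH2Cl2, −78 °C; aq potassium sodium tartrate
Reagents that add atoms: none
Why: Partial ester reduction with i-Bu2AlH holds at the tetrahedral aluminium hemiacetal until work-up and so delivers the aldehyde (future carbon a) beside the untouched acetal.

Step 6
Reactants: 7 (R)-citronellic acid; 8 (R)-4-benzyl-1,3-oxazolidin-2-one
Product: 10 (R)-4-benzyl-3-[(R)-3,7-dimethyloct-6-enoyl]-1,3-oxazolidin-2-one, via mixed pivalic anhydride 9 (not isolated)
Conditions: t-BuCOCl, Et3N, THF, −20 °C; then LiCl, 8, rt
Reagents that add atoms: none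
Why: N-Acylation of the oxazolidinone through a mixed anhydride with LiCl activation loads the auxiliary without strong base and leaves the chiral-pool centre j unchanged.

Step 7
Reactants: 10 (R)-4-benzyl-3-[(R)-3,7-dimethyloct-6-enoyl]-1,3-oxazolidin-2-one; 6 (R)-5,5-dimethoxy-3-methylpentanal
Product: 12 (R)-4-benzyl-3-{(2R,3S,5R)-3-hydroxy-7,7-dimethoxy-5-methyl-2-[(2R)-6-methylhept-5-en-2-yl]heptanoyl}-1,3-oxazolidin-2-one, via Z-boron enolate 11 (not isolated)
Conditions: n-Bu2BOTf, Et3N, CH2Cl2, −78 → 0 °C; 6, −78 → 0 °C; pH 7 buffer, MeOH, 30% H2O2, 0 °C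
Reagents that add atoms: none
Why: Evans syn aldol, in which the Z-boron enolate reacts through a closed Zimmerman–Traxler chair on the face away from the benzyl group, so that i and a are set 2,3-syn under auxiliary control (i as in the target, a deliberately epimeric to it) whatever the remote centres c and j prefer.

Step 8
Reactants: 12 syn aldol imide
Product: 13 (2R,3S,5R)-3-hydroxy-N,7,7-trimethoxy-N,5-dimethyl-2-[(2R)-6-methylhept-5-en-2-yl]heptanamide
Conditions: MeONHMe·HCl, AlMe3, CH2Cl2, −10 °C → rt; aq potassium sodium tartrate
Reagents that add atoms: N,O-dimethylhydroxylamine hydrochloride, CNOC.Cl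
Why: Aluminium-amide transamination (Weinreb amide formation) of a β-hydroxy imide is steered to the exocyclic acyl group by the aluminium alkoxide of the free hydroxyl and does not epimerise i.

Step 9
Reactants: 13 Weinreb amide; 14 methyl acetate
Product: 16 methyl (4R,5S,7R)-5-hydroxy-9,9-dimethoxy-7-methyl-4-[(2R)-6-methylhept-5-en-2-yl]-3-oxononanoate, via lithium enolate of methyl acetate 15 (not isolated)
Conditions: LiN(i-Pr)2, 14 (4 equiv each), THF, −78 °C; 13, −78 → −30 °C; AcOH, −78 °C
Reagents that add atoms: none
Why: Crossed Claisen-type acylation of an ester enolate by a Weinreb amide stops at the chelated tetrahedral adduct, so exactly one acetate unit (g plus the ester) is added while the aldol array is carried safely as its lithium alkoxide.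

Step 10
Reactants: 16 hydroxy acetal β-keto ester
Product: 19 methyl (1R,2S,4R,5S,7R)-7-methyl-4-[(2R)-6-methylhept-5-en-2-yl]-3-oxo-9-oxabicyclo[3.3.1]nonane-2-carboxylate, via bis(trimethylsilyl) derivative 17 (not isolated), via cyclic oxocarbenium triflate 18 (not isolated)
Conditions: i-Pr2NEt (2.2 equiv), Me3SiOTf (2.6 equiv), CH2Cl2, −78 → −30 °C; aq NaHCO3
Reagents that add atoms: none
Why: Me3SiOTf and i-Pr2NEt first silylate the hydroxyl on a and the β-keto ester (17); the Me3SiOTf left over ionises the dimethyl acetal, the silyl ether oxygen closes on f (6-exo-trig, tetrahydropyran ring O–a–b–c–d–f), loss of the second methoxy group gives oxocarbenium ion 18, and enol silane carbon g then bonds to f. The closest known reaction type is the intramolecular Mukaiyama-type addition of a silyl enol ether to a six-membered oxocarbenium ion, as it operates in the second stage of the silyl-triflate-catalysed (3+5) annulation between 1,5-dicarbonyl compounds and 1,3-bis(silyloxy)dienes. The C–C closure is 6-(enolendo)-endo-trig for the pyranone ring O–a–i–h–g–f and, read along the carbon periphery a–b–c–d–f–g–h–i, it is at the same time the closure of the eight-membered carbocycle. The new centre f is controlled by a: the tether lets g reach f only on the face that carries the pseudoaxial chain on a, which is also the stereoelectronically preferred axial approach in a chair-like transition state, and this chair keeps the methyl on c equatorial only for the a-epimer installed in step 7; the new centre g is epimerisable and should settle with the ester equatorial, while i already carries its side chain equatorially. The step needs C- rather than O-attack, g rather than i as the nucleophile, and capture faster than proton loss from d or Prins attack by the side-chain alkene; soft silylation enolises only the doubly activated position g, g sits at six-ring distance from f, and the alkene could reach f only through a ring of eight or more atoms.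

Step 11
Reactants: 19 oxabicyclic β-keto ester
Product: 22 methyl (3R,4S,6R)-6-methyl-3-[(2R)-6-methylhept-5-en-2-yl]-4-(triethylsilyloxy)-2-(trifluoromethylsulfonyloxy)cycloocta-1,7-diene-1-carboxylate (both ring alkenes cis), via disodium alkoxide dienolate 20 (not isolated), via O-triethylsilyl sodium dienolate 21 (not isolated)
Conditions: NaH (2.5 equiv), THF, 0 → 40 °C; Et3SiCl (1.0 equiv), −78 → −30 °C; Comins' reagent, −78 → 0 °C
Reagents that add atoms: chlorotriethylsilane, CC[Si](Cl)(CC)CC; N-(5-chloropyridin-2-yl)bis(trifluoromethanesulfonimide) (Comins' reagent), O=S(=O)(N(c1ccc(Cl)cn1)S(=O)(=O)C(F)(F)F)C(F)(F)F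
Why: E1cB opening (retro-oxa-Michael) of the β-alkoxy β-keto ester enolate breaks f–O, the alkylidene keto ester so formed loses a proton from d to give the extended dienolate, irreversible loss of H2 with the second equivalent of NaH pulls the otherwise unfavourable equilibrium to 20 (NaH being too poor a kinetic base to deprotonate i), and the far more nucleophilic alkoxide is silylated before the stabilised dienolate is O-sulfonylated (enol triflate formation).

Step 12
Reactants: 22 dienyl triflate; 23 (tributylstannyl)methanol
Product: 26 hydroxy dienyl butenolide (cycloocta[c]furan-1(3H)-one core, cis d=f alkene, (S)-OH on a, (R)-methyl on c, (S)-configured i bearing the (R)-6-methylhept-5-en-2-yl group), via hydroxymethyl dienoate 24 (not isolated), via silylated butenolide 25 (not isolated)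
Conditions: Pd(PPh3)4 (5 mol %), LiCl (3 equiv), dioxane, 90 °C; then 1 M HCl, THF, rt
Reagents that add atoms: none
Why: Stille coupling of the electron-poor enol triflate with the hydroxymethyl stannane places CH2OH on h cis to the ester on g, so lactonisation to the butenolide follows by itself, and the acid stage completes it while hydrolysing the triethylsilyl ether.

Step 13
Reactants: 26 hydroxy dienyl butenolide
Product: 27 inverted 4-nitrobenzoate ((R)-configured a, otherwise as 26)
Conditions: 4-O2NC6H4CO2H, PPh3, DIAD, toluene, 0 °C → rt
Reagents that add atoms: 4-nitrobenzoic acid, OC(=O)c1ccc(cc1)[N+](=O)[O-]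
Why: Mitsunobu reaction with the more acidic 4-nitrobenzoic acid, the variant established for hindered menthol-type secondary alcohols where acetic acid performs poorly, displaces the oxyphosphonium group by SN2 with inversion at a, and elimination into conjugation is disfavoured because the hydrogen on i is cis to the leaving group.

Step 14
Reactants: 27 inverted 4-nitrobenzoate
Product: 28 inverted alcohol ((R)-OH on a)
Conditions: K2CO3 (cat.), MeOH, 0 °C
Reagents that add atoms: none
Why: Carbonate-catalysed transesterification cleaves the activated nitrobenzoate at the acyl–oxygen bond (no change at a) much faster than the butenolide can be opened or enolised.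

Step 15
Reactants: 28 inverted alcohol
Product: 29 dienyl butenolide acetate ((R)-OAc on a)
Conditions: Ac2O, 4-(dimethylamino)pyridine (cat.), pyridine, CH2Cl2, rt
Reagents that add atoms: acetic anhydride, CC(=O)OC(C)=O
Why: Nucleophile-catalysed acetylation of the secondary alcohol proceeds with retention at a.

Step 16
Reactants: 29 dienyl butenolide acetate
Product: 30 cyclopropane acetate (the target skeleton with the intact prenyl terminus)
Conditions: CH2N2 (excess, in Et2O), Pd(OAc)2 (5 mol %), Et2O, 0 °C
Reagents that add atoms: diazomethane, C=[N+]=[N-]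
Why: Palladium-catalysed cyclopropanation with diazomethane is governed by alkene coordination and therefore takes cis-1,2-disubstituted and conjugated alkenes but spares trisubstituted ones (an electrophilic zinc carbenoid would choose the electron-rich side-chain alkene instead), and the syn-specific CH2 transfer should come from the peripheral face of d=f, opposite to ring carbon b in the conformer that keeps the hydrogen on c in the alkene plane (allylic 1,3-strain), which sets d and f with the methylene trans to the methyl on c.

Step 17
Reactants: 30 cyclopropane acetate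
Product: 31 target CNP0205234.1
Conditions: O2, 5,10,15,20-tetraphenylporphyrin (cat.), visible light, CH2Cl2, −20 °C; chromatography
Reagents that add atoms: dioxygen, O=O
Why: Schenck ene reaction, in which singlet oxygen touches only the electron-rich trisubstituted alkene and abstraction of an allylic CH2 hydrogen moves the double bond to the E-disubstituted position with the hydroperoxide on the tertiary carbon, while competing abstraction from the cis methyl group lowers the return and calls for chromatographic separation.

Compound list
1 | 3-methylglutaric anhydride | CC1CC(=O)OC(=O)C1 | starting material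
2 | (S)-5-methoxy-3-methyl-5-oxopentanoic acid | COC(=O)C[C@@H](C)CC(=O)O | intermediate
3 | methyl (S)-5-hydroxy-3-methylpentanoate | COC(=O)C[C@@H](C)CCO | intermediate
4 | methyl (S)-3-methyl-5-oxopentanoate | COC(=O)C[C@@H](C)CC=O | intermediate
5 | methyl (S)-5,5-dimethoxy-3-methylpentanoate | COC(=O)C[C@@H](C)CC(OC)OC | intermediate
6 | (R)-5,5-dimethoxy-3-methylpentanal | O=CC[C@@H](C)CC(OC)OC | intermediate
7 | (R)-citronellic acid, (R)-3,7-dimethyloct-6-enoic acid | OC(=O)C[C@H](C)CCC=C(C)C | starting material
8 | (R)-4-benzyl-1,3-oxazolidin-2-one | O=C1N[C@H](Cc2ccccc2)CO1 | starting material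
9 | (R)-3,7-dimethyloct-6-enoic pivalic anhydride (not isolated) | CC(C)(C)C(=O)OC(=O)C[C@H](C)CCC=C(C)C | intermediate
10 | (R)-4-benzyl-3-[(R)-3,7-dimethyloct-6-enoyl]-1,3-oxazolidin-2-one | O=C(C[C@H](C)CCC=C(C)C)N1[C@H](Cc2ccccc2)COC1=O | intermediate
11 | (Z)-dibutylboron enolate of 10 (not isolated) | CCCCB(CCCC)O/C(=C\[C@H](C)CCC=C(C)C)N1[C@H](Cc2ccccc2)COC1=O | intermediate
12 | (R)-4-benzyl-3-{(2R,3S,5R)-3-hydroxy-7,7-dimethoxy-5-methyl-2-[(2R)-6-methylhept-5-en-2-yl]heptanoyl}-1,3-oxazolidin-2-one | O=C([C@H]([C@H](C)CCC=C(C)C)[C@@H](O)C[C@@H](C)CC(OC)OC)N1[C@H](Cc2ccccc2)COC1=O | intermediate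
13 | (2R,3S,5R)-3-hydroxy-N,7,7-trimethoxy-N,5-dimethyl-2-[(2R)-6-methylhept-5-en-2-yl]heptanamide | CON(C)C(=O)[C@H]([C@H](C)CCC=C(C)C)[C@@H](O)C[C@@H](C)CC(OC)OC | intermediate
14 | methyl acetate | COC(C)=O | starting material
15 | lithium enolate of methyl acetate (not isolated) | [Li+].[O-]C(=C)OC | intermediate
16 | methyl (4R,5S,7R)-5-hydroxy-9,9-dimethoxy-7-methyl-4-[(2R)-6-methylhept-5-en-2-yl]-3-oxononanoate (key-step precursor; a epimeric to the target) | COC(=O)CC(=O)[C@H]([C@H](C)CCC=C(C)C)[C@@H](O)C[C@@H](C)CC(OC)OC | intermediate
17 | trimethylsilyl ether (on a) and trimethylsilyl enol ether (h–O, g=h, geometry open) of 16 (not isolated) | COC(=O)C=C(O[Si](C)(C)C)[C@H]([C@H](C)CCC=C(C)C)[C@@H](O[Si](C)(C)C)C[C@@H](C)CC(OC)OC | intermediate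
18 | six-membered a–O–f oxocarbenium triflate carrying the enol silane chain on a (not isolated) | COC(=O)C=C(O[Si](C)(C)C)[C@H]([C@H](C)CCC=C(C)C)[C@@H]1C[C@@H](C)CC=[O+]1.[O-]S(=O)(=O)C(F)(F)F | intermediate
19 | methyl (1R,2S,4R,5S,7R)-7-methyl-4-[(2R)-6-methylhept-5-en-2-yl]-3-oxo-9-oxabicyclo[3.3.1]nonane-2-carboxylate (key-step product) | O1[C@H]2C[C@@H](C)C[C@@H]1[C@H](C(=O)OC)C(=O)[C@@H]2[C@H](C)CCC=C(C)C | intermediate
20 | disodium salt: alkoxide on a, dienolate d=f–g=h–O (not isolated) | [Na+].[Na+].[O-][C@H]1C[C@@H](C)/C=C\C(C(=O)OC)=C([O-])/[C@@H]1[C@H](C)CCC=C(C)C | intermediate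
21 | sodium dienolate with triethylsilyl ether on a (not isolated) | [Na+].CC[Si](CC)(CC)O[C@H]1C[C@@H](C)/C=C\C(C(=O)OC)=C([O-])/[C@@H]1[C@H](C)CCC=C(C)C | intermediate
22 | methyl (3R,4S,6R)-6-methyl-3-[(2R)-6-methylhept-5-en-2-yl]-4-(triethylsilyloxy)-2-(trifluoromethylsulfonyloxy)cycloocta-1,7-diene-1-carboxylate | CC[Si](CC)(CC)O[C@H]1C[C@@H](C)/C=C\C(C(=O)OC)=C(OS(=O)(=O)C(F)(F)F)/[C@@H]1[C@H](C)CCC=C(C)C | intermediate
23 | (tributylstannyl)methanol | CCCC[Sn](CO)(CCCC)CCCC | starting material
24 | 2-(hydroxymethyl) analogue of 22 (CH2OH on h in place of the triflate; not isolated) | CC[Si](CC)(CC)O[C@H]1C[C@@H](C)/C=C\C(C(=O)OC)=C(CO)/[C@@H]1[C@H](C)CCC=C(C)C | intermediate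
25 | dienyl butenolide with triethylsilyl ether on a (not isolated) | CC[Si](CC)(CC)O[C@H]1C[C@@H](C)/C=C\C2=C(COC2=O)[C@@H]1[C@H](C)CCC=C(C)C | intermediate
26 | hydroxy dienyl butenolide, (S)-OH on a | O[C@H]1C[C@@H](C)/C=C\C2=C(COC2=O)[C@@H]1[C@H](C)CCC=C(C)C | intermediate
27 | 4-nitrobenzoate with inverted, (R)-configured a | O=C(O[C@@H]1C[C@@H](C)/C=C\C2=C(COC2=O)[C@@H]1[C@H](C)CCC=C(C)C)c1ccc(cc1)[N+](=O)[O-] | intermediate
28 | hydroxy dienyl butenolide, (R)-OH on a | O[C@@H]1C[C@@H](C)/C=C\C2=C(COC2=O)[C@@H]1[C@H](C)CCC=C(C)C | intermediate
29 | dienyl butenolide acetate, (R)-OAc on a | CC(=O)O[C@@H]1C[C@@H](C)/C=C\C2=C(COC2=O)[C@@H]1[C@H](C)CCC=C(C)C | intermediate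
30 | cyclopropane acetate (d S, f S; methylene trans to the methyl on c, cis to OAc) with prenyl terminus | CC(=O)O[C@@H]1C[C@@H](C)[C@@H]2C[C@@H]2C2=C(COC2=O)[C@@H]1[C@H](C)CCC=C(C)C | intermediate
31 | CNP0205234.1, (E)-allylic tertiary hydroperoxide | CC(=O)O[C@@H]1C[C@@H](C)[C@@H]2C[C@@H]2C2=C(COC2=O)[C@@H]1[C@H](C)C/C=C/C(C)(C)OO | target

Total step count: 17. Longest linear sequence: 16 steps (steps 1–5 and 7–17, from 1).

Steps most likely to fail

Step 10 (key step).
- What may go wrong: the oxocarbenium ion may lose a proton from d faster than it is captured. The ambident enol silane may bond through oxygen. The conformer with the bulky chain on a axial may be too sparsely populated.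
- Fallback (sets out from 13, returns at 19): the f–g bond is made intermolecularly and the bicycle is closed by acylation at h–g instead.
- Camphorsulfonic acid (cat.) in CH2Cl2 turns 13 into the cyclic methyl acetal F1.
- Me3SiOTf-promoted Mukaiyama-type addition of 1-methoxy-1-(trimethylsilyloxy)ethene to the derived oxocarbenium ion gives the 2,6-cis tetrahydropyranyl acetate F2 together with its f-epimer F3.
- KOt-Bu in THF equilibrates the two by reversible retro-oxa-Michael and oxa-Michael addition. Only the cis isomer, through its diaxial chair, can undergo Dieckmann-type attack of the ester enolate on the Weinreb amide, so the stabilised enolate of 19 acts as the sink.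

Step 11.
- What may go wrong: the opening may stall because the closed enolate is the more stable monoanion. The transient aldolate may fragment by retro-aldol cleavage of a–i. The two anionic sites may not be told apart by the two electrophiles.
- Fallback (sets out from 19, returns at 22): a silylative, Lewis-acid-driven elimination that never passes through a free alkoxide.
- Et3SiOTf and Et3N in CH2Cl2 (0 °C → rt) enolise g softly, silylate the bridging oxygen, break f–O and remove a proton from d. Two strong Si–O bonds provide the driving force, giving the bis(triethylsilyl) dienol ether F4.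
- The far more labile dienol silyl ether is then exchanged selectively with Bu4N[Ph3SiF2] and Comins' reagent in THF at low temperature to give 22.

Step 16.
- What may go wrong: carbene transfer to a hindered, conjugated cis-alkene may be too slow to compete with decomposition of diazomethane, or the two alkene faces may not be distinguished well enough.
- Fallback (sets out from 29, returns at 30): the side-chain alkene is taken out of play so that a much more reactive electrophilic zinc carbenoid can be used.
- Lemieux–Johnson cleavage (OsO4 cat., NaIO4, 2,6-lutidine, dioxane–H2O) attacks only the electron-rich trisubstituted alkene and gives the side-chain aldehyde F5.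
- HC(OMe)3 with pyridinium tosylate gives the dimethyl acetal F6.
- CF3CO2ZnCH2I (from Et2Zn, CF3CO2H and CH2I2, CH2Cl2, 0 °C) cyclopropanates d=f, the only alkene left that is not tetrasubstituted and electron-poor, to the cyclopropyl acetal F7.
- Aqueous acid releases the cyclopropyl aldehyde F8.
- Wittig olefination with Ph3P=CMe2 (from isopropyltriphenylphosphonium iodide and n-BuLi, THF, −78 °C) rebuilds the prenyl terminus of 30.

Further compounds
F1 | step 10 | cyclic methyl acetal of 13 (2-methoxytetrahydropyran, anomeric mixture) | COC1C[C@H](C)C[C@H](O1)[C@@H]([C@H](C)CCC=C(C)C)C(=O)N(C)OC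
F2 | step 10 | 2,6-cis tetrahydropyranyl acetate bearing the Weinreb amide chain on a | COC(=O)C[C@H]1C[C@H](C)C[C@H](O1)[C@@H]([C@H](C)CCC=C(C)C)C(=O)N(C)OC
F3 | step 10 | f-epimer of F2 (2,6-trans) | COC(=O)C[C@@H]1C[C@H](C)C[C@H](O1)[C@@H]([C@H](C)CCC=C(C)C)C(=O)N(C)OC
F4 | step 11 | bis(triethylsilyl) compound: silyl ether on a, dienol silyl ether on h | CC[Si](CC)(CC)O[C@H]1C[C@@H](C)/C=C\C(C(=O)OC)=C(O[Si](CC)(CC)CC)/[C@@H]1[C@H](C)CCC=C(C)C
F5 | step 16 | dienyl butenolide acetate with side-chain aldehyde | CC(=O)O[C@@H]1C[C@@H](C)/C=C\C2=C(COC2=O)[C@@H]1[C@H](C)CCC=O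
F6 | step 16 | dimethyl acetal of F5 | CC(=O)O[C@@H]1C[C@@H](C)/C=C\C2=C(COC2=O)[C@@H]1[C@H](C)CCC(OC)OC
F7 | step 16 | cyclopropyl dimethyl acetal | CC(=O)O[C@@H]1C[C@@H](C)[C@@H]2C[C@@H]2C2=C(COC2=O)[C@@H]1[C@H](C)CCC(OC)OC
F8 | step 16 | cyclopropyl aldehyde | CC(=O)O[C@@H]1C[C@@H](C)[C@@H]2C[C@@H]2C2=C(COC2=O)[C@@H]1[C@H](C)CCC=O
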